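**Retrosynthetic overview**

1. Target ⇐ hydride reduction of a cis-fused 2-aryl-oxolane γ-lactone, in which the hydroxymethyl carbon on C3 (as C=O) is esterified by the carbinol oxygen of the C4 side chain; this temporary ring locks C3/C4 cis.
2. That lactone ⇐ acid epimerisation at C2 ⇐ all-cis hydrogenation of a flat 1H,3H-furo[3,4-c]furan-1-one, whose furan ring is the oxolane (O1, C2–C5) at the aromatic oxidation level and whose only stereocentre (carbinol carbon C7) steers the hydrogen.
3. Key disconnection: O1–C5 and C3–C4 of the furan are cut together, giving an acyclic propargylic α-diazo-β-keto ester. A dirhodium carbenoid/alkyne cascade closes the lactone ring first (5-exo-dig) and the furan ring second, in one operation.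
4. Enabling feature: C3 lies between the aryl-bearing C2 (whose oxygen is O1) and the hydroxymethyl carbon, so it can be the diazo carbon of a 1,3-dicarbonyl unit. C4–C5 can be a terminal alkyne on C7, and the 1,4-relationship between the hydroxymethyl carbon and the C7 oxygen gives a three-atom ester tether.
5. Precursors: an acyl Meldrum's acid from 4-(benzyloxy)-3-methoxybenzoic acid, and an (R)-propargylic alcohol from vanillin (pivalate, Grignard addition, lipase resolution).

Key step: step 7

Remarks:
- Locants used in all Why lines are those of the target: oxolane O1, C2 (aryl), C3 (CH2OH), C4 (side chain), C5 (CH2); C7 is the carbinol carbon.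
- Assumption: the lipase shows its usual size preference (aryl large, ethynyl medium), which makes the (R)-acetate the fast-reacting enantiomer.
- C7 keeps one spatial arrangement from compound 6 to the target; its descriptor reads S only in 13, where the furan carbon outranks the aryl group.

**Route**

Step 1
Reactants: 1 vanillin
Product: 2 4-formyl-2-methoxyphenyl 2,2-dimethylpropanoate
Conditions: PivCl, Et3N, DMAP (cat.), CH2Cl2, 0 °C to rt
Reagents that add atoms: pivaloyl chloride CC(C)(C)C(=O)Cl
Why: Base-mediated O-acylation of the phenol (nucleophilic acyl substitution); the pivalate should survive the Grignard and lipase steps, makes its arene a poor cation-stabilising group, and is removed by hydride in step 10.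

Step 2
Reactants: 2 4-formyl-2-methoxyphenyl 2,2-dimethylpropanoate; 3 ethynylmagnesium bromide
Product: 5 racemic 4-[1-(acetyloxy)prop-2-yn-1-yl]-2-methoxyphenyl 2,2-dimethylpropanoate, via bromomagnesium alkoxide 4 (not isolated)
Conditions: HC≡CMgBr (1.1 equiv), THF, −78 to 0 °C; then Ac2O, 0 °C to rt
Reagents that add atoms: acetic anhydride CC(=O)OC(C)=O
Why: Grignard addition to the aldehyde at low temperature, where the hindered aryl ester should not be attacked, then O-acetylation of the magnesium alkoxide in the same flask; C7 is formed racemic and is resolved in step 3.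

Step 3
Reactants: 5 racemic 4-[1-(acetyloxy)prop-2-yn-1-yl]-2-methoxyphenyl 2,2-dimethylpropanoate
Product: 6 4-[(1R)-1-hydroxyprop-2-yn-1-yl]-2-methoxyphenyl 2,2-dimethylpropanoate
Conditions: immobilised Candida antarctica lipase B, aq. NaH2PO4/Na2HPO4 buffer (pH 7)–MTBE, 30 °C, stopped near half conversion; chromatography
Reagents that add atoms: none
Why: Lipase-catalysed enantioselective ester hydrolysis (kinetic resolution) should cleave the (R)-acetate, which fixes C7 of the target as the free (R)-alcohol while the (S)-acetate stays and is separated; the hindered aryl pivalate should not be accepted by the enzyme.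

Step 4
Reactants: 7 4-(benzyloxy)-3-methoxybenzoic acid; 8 Meldrum's acid
Product: 9 5-{[4-(benzyloxy)-3-methoxyphenyl](hydroxy)methylidene}-2,2-dimethyl-1,3-dioxane-4,6-dione
Conditions: DCC, DMAP, CH2Cl2, 0 °C to rt
Reagents that add atoms: none
Why: Carbodiimide-mediated C-acylation of Meldrum's acid, the standard entry to acyl Meldrum's acids as storable acylketene precursors; no stereocentre is involved.

Step 5
Reactants: 6 4-[(1R)-1-hydroxyprop-2-yn-1-yl]-2-methoxyphenyl 2,2-dimethylpropanoate; 9 the acyl Meldrum's acid
Product: 11 (1R)-1-{3-methoxy-4-[(2,2-dimethylpropanoyl)oxy]phenyl}prop-2-yn-1-yl 3-[4-(benzyloxy)-3-methoxyphenyl]-3-oxopropanoate, via aroylketene 10 (not isolated)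
Conditions: toluene, 90 °C
Reagents that add atoms: none
Why: Thermolysis of the acyl Meldrum's acid (loss of acetone and CO2) gives an aroylketene that the secondary alcohol traps under neutral conditions (acylketene route to β-keto esters), so the benzylic, propargylic C7 centre is acylated on oxygen without ionisation or epimerisation.

Step 6
Reactants: 11 the propargylic β-keto ester
Product: 12 (1R)-1-{3-methoxy-4-[(2,2-dimethylpropanoyl)oxy]phenyl}prop-2-yn-1-yl 3-[4-(benzyloxy)-3-methoxyphenyl]-2-diazo-3-oxopropanoate
Conditions: 4-acetamidobenzenesulfonyl azide, Et3N, MeCN, 0 °C to rt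
Reagents that add atoms: 4-acetamidobenzenesulfonyl azide CC(=O)Nc1ccc(cc1)S(=O)(=O)N=[N+]=[N-]
Why: Regitz diazo transfer to the activated methylene between ketone and ester, run with a mild amine base that leaves the pivalate, the terminal alkyne and C7 untouched.

Step 7
Reactants: 12 the propargylic α-diazo-β-keto ester
Product: 13 4-[(3S)-6-[4-(benzyloxy)-3-methoxyphenyl]-1-oxo-1H,3H-furo[3,4-c]furan-3-yl]-2-methoxyphenyl 2,2-dimethylpropanoate
Conditions: Rh2(OAc)4 (2 mol%), benzene, 80 °C, slow addition of 12
Reagents that add atoms: none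
Why: Dirhodium tetraacetate turns the diazo group into a rhodium carbenoid at the future C3, which adds across the tethered alkyne (carbene/alkyne metathesis, directly or through a cyclopropene) so that C3 bonds to the internal alkyne carbon (future C4) and the carbene character moves to the terminal carbon (future C5); the aroyl oxygen (future O1) then attacks this vinyl carbenoid and the catalyst leaves, which forms the O1–C5 bond and the aromatic furan. The closest known reaction type is the dirhodium-carboxylate-catalysed cyclisation of alk-2-ynyl 2-diazo-3-oxoalkanoates to furo[3,4-c]furanones. The lactone ring closes in the 5-exo-dig mode (C3 onto C4 through the C(=O)–O–C7 tether), and the furan ring closes by 1,5-cyclisation of the carbonyl–vinylcarbene array O1=C2–C3=C4–C5. No new stereocentre is formed because C2 to C5 all become sp2, and C7 is a spectator whose four bonds are not touched. The step needs chemoselectivity for the alkyne over the arene rings, the benzylic C–H bonds and the ether oxygen, and regioselectivity for the internal alkyne carbon; the three-atom ester tether allows only the 5-exo approach, and the lactone carbonyl oxygen is held in the new ring, so only the ketone oxygen can reach C5.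

Step 8
Reactants: 13 the furo[3,4-c]furanone
Product: 14 4-[(3R,3aR,6R,6aS)-6-(4-hydroxy-3-methoxyphenyl)-1-oxotetrahydro-1H,3H-furo[3,4-c]furan-3-yl]-2-methoxyphenyl 2,2-dimethylpropanoate
Conditions: H2 (5 atm), 10% Pd/C, EtOAc, rt
Reagents that add atoms: none
Why: Heterogeneous catalytic hydrogenation with syn delivery of hydrogen: the planar furo-lactone should bind through the face opposite the aryl group on C7, so the hydrogens at C4, C3 and C2 all enter cis to H7, which sets C4 and the cis ring fusion at C3 as in the target and places the C2 aryl group provisionally on the concave face, while the benzyl ether is hydrogenolysed in the same operation.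

Step 9
Reactants: 14 the all-cis lactone
Product: 15 4-[(3R,3aR,6S,6aS)-6-(4-hydroxy-3-methoxyphenyl)-1-oxotetrahydro-1H,3H-furo[3,4-c]furan-3-yl]-2-methoxyphenyl 2,2-dimethylpropanoate
Conditions: CF3CO2H (3 equiv), CH2Cl2, 0 °C to rt
Reagents that add atoms: none
Why: Acid-mediated epimerisation of a 4-hydroxybenzylic ether: reversible SN1 ionisation of the C2–O1 bond to the quinone-methide-like cation and 5-exo re-closure by the C5 hydroxyl put C2 under thermodynamic control, which should move its aryl group from the crowded concave face to the convex face (2,3-trans as in the target), while the C7–O bond stays intact because its aryl group is deactivated by the pivaloyloxy group.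

Step 10
Reactants: 15 the C2-exo lactone
Product: 16 4-[(2S,3R,4R)-4-[(R)-hydroxy(4-hydroxy-3-methoxyphenyl)methyl]-3-(hydroxymethyl)oxolan-2-yl]-2-methoxyphenol
Conditions: LiAlH4 (excess), THF, 0 °C to rt; aq. potassium sodium tartrate work-up
Reagents that add atoms: none
Why: Hydride reduction of the γ-lactone to the 1,4-diol (hydroxymethyl group on C3 and free C7 carbinol, with the C7–O bond and hence its configuration retained) with simultaneous reductive cleavage of the aryl pivalate, a reduction type that tolerates free phenols when worked up near neutral pH.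

**Compound list**

1 | vanillin (4-hydroxy-3-methoxybenzaldehyde) | O=Cc1ccc(O)c(OC)c1 | starting material
2 | 4-formyl-2-methoxyphenyl 2,2-dimethylpropanoate | O=Cc1ccc(OC(=O)C(C)(C)C)c(OC)c1 | intermediate
3 | ethynylmagnesium bromide | C#C[Mg]Br | starting material
4 | bromomagnesium alkoxide of racemic 4-(1-hydroxyprop-2-yn-1-yl)-2-methoxyphenyl 2,2-dimethylpropanoate (not isolated) | C#CC(O[Mg]Br)c1ccc(OC(=O)C(C)(C)C)c(OC)c1 | intermediate
5 | racemic 4-[1-(acetyloxy)prop-2-yn-1-yl]-2-methoxyphenyl 2,2-dimethylpropanoate | CC(=O)OC(C#C)c1ccc(OC(=O)C(C)(C)C)c(OC)c1 | intermediate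
6 | 4-[(1R)-1-hydroxyprop-2-yn-1-yl]-2-methoxyphenyl 2,2-dimethylpropanoate | C#C[C@@H](O)c1ccc(OC(=O)C(C)(C)C)c(OC)c1 | intermediate
7 | 4-(benzyloxy)-3-methoxybenzoic acid | O=C(O)c1ccc(OCc2ccccc2)c(OC)c1 | starting material
8 | Meldrum's acid (2,2-dimethyl-1,3-dioxane-4,6-dione) | CC1(C)OC(=O)CC(=O)O1 | starting material
9 | 5-{[4-(benzyloxy)-3-methoxyphenyl](hydroxy)methylidene}-2,2-dimethyl-1,3-dioxane-4,6-dione | CC1(C)OC(=O)C(=C(O)c2ccc(OCc3ccccc3)c(OC)c2)C(=O)O1 | intermediate
10 | 3-[4-(benzyloxy)-3-methoxyphenyl]-3-oxoprop-1-en-1-one (aroylketene, not isolated) | O=C=CC(=O)c1ccc(OCc2ccccc2)c(OC)c1 | intermediate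
11 | (1R)-1-{3-methoxy-4-[(2,2-dimethylpropanoyl)oxy]phenyl}prop-2-yn-1-yl 3-[4-(benzyloxy)-3-methoxyphenyl]-3-oxopropanoate | C#C[C@@H](OC(=O)CC(=O)c1ccc(OCc2ccccc2)c(OC)c1)c1ccc(OC(=O)C(C)(C)C)c(OC)c1 | intermediate
12 | (1R)-1-{3-methoxy-4-[(2,2-dimethylpropanoyl)oxy]phenyl}prop-2-yn-1-yl 3-[4-(benzyloxy)-3-methoxyphenyl]-2-diazo-3-oxopropanoate | C#C[C@@H](OC(=O)C(=[N+]=[N-])C(=O)c1ccc(OCc2ccccc2)c(OC)c1)c1ccc(OC(=O)C(C)(C)C)c(OC)c1 | intermediate
13 | 4-[(3S)-6-[4-(benzyloxy)-3-methoxyphenyl]-1-oxo-1H,3H-furo[3,4-c]furan-3-yl]-2-methoxyphenyl 2,2-dimethylpropanoate | O=C1O[C@@H](c3ccc(OC(=O)C(C)(C)C)c(OC)c3)c2coc(-c4ccc(OCc5ccccc5)c(OC)c4)c21 | intermediate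
14 | 4-[(3R,3aR,6R,6aS)-6-(4-hydroxy-3-methoxyphenyl)-1-oxotetrahydro-1H,3H-furo[3,4-c]furan-3-yl]-2-methoxyphenyl 2,2-dimethylpropanoate (all four ring hydrogens cis, both aryl groups endo) | O=C1O[C@@H](c3ccc(OC(=O)C(C)(C)C)c(OC)c3)[C@H]2CO[C@@H](c4ccc(O)c(OC)c4)[C@@H]12 | intermediate
15 | 4-[(3R,3aR,6S,6aS)-6-(4-hydroxy-3-methoxyphenyl)-1-oxotetrahydro-1H,3H-furo[3,4-c]furan-3-yl]-2-methoxyphenyl 2,2-dimethylpropanoate (aryl at C6 exo, aryl at C3 endo) | O=C1O[C@@H](c3ccc(OC(=O)C(C)(C)C)c(OC)c3)[C@H]2CO[C@H](c4ccc(O)c(OC)c4)[C@@H]12 | intermediate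
16 | 4-[(2S,3R,4R)-4-[(R)-hydroxy(4-hydroxy-3-methoxyphenyl)methyl]-3-(hydroxymethyl)oxolan-2-yl]-2-methoxyphenol | COc1cc([C@H]2OC[C@H]([C@@H](O)c3ccc(O)c(OC)c3)[C@@H]2CO)ccc1O | target

**Step count**

Total: 10 steps. Longest linear sequence: 9 steps (vanillin through steps 1, 2, 3, 5, 6, 7, 8, 9, 10).

**Steps most likely to fail**

1. Step 8. Hydrogenolysis of benzylic C–O bonds (the lactone C7–O bond, or the C2–O1 bond once the ring is saturated and the phenol is free) may compete with the slow saturation of the tetrasubstituted, ester-conjugated C2=C3 bond. The fallback sets out from 13 and splits the reduction into stages that keep the benzyl ether. H2 (1 atm) over 5% Rh/Al2O3 in EtOAc should reduce only the C4=C5 enol ether bond, anti to the C7 aryl group, to give the 3a,4-dihydrofuran benzyl ether F1. Ionic hydrogenation (Et3SiH, CF3CO2H, CH2Cl2, −20 °C; protonation at C3, then hydride to the 2-aryl oxocarbenium ion from the convex face) should give the all-cis saturated lactone benzyl ether F2. Transfer hydrogenolysis (Pd/C, cyclohexa-1,4-diene, EtOH, rt) then removes the benzyl group, and the route is rejoined at 14.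

2. Step 9. The benzylic cation may lose the C3 proton to give a conjugated arylidene lactone instead of re-closing, or equilibration may be slow. The fallback sets out from 14 and replaces the cationic epimerisation by a radical one. The phenol is acetylated (Ac2O, pyridine) to the all-cis lactone aryl acetate F3. Thiol-catalysed reversible hydrogen-atom abstraction at the C2–H bond, which is benzylic and α to the ether oxygen (tri-tert-butoxysilanethiol cat., AIBN, benzene, 80 °C), should equilibrate C2 to the C2-exo lactone aryl acetate F4. The LiAlH4 conditions of step 10 then cleave the acetate together with the pivalate and the lactone, so the route is rejoined at 16.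

3. Step 7. The carbenoid may be diverted (addition into the neighbouring arene ring, carbene dimerisation), or the electron-rich 3,4-fused furan may not survive the hot reaction mixture. The fallback is diazo-free and sets out from 11. A Conia-ene cyclisation (In(NTf2)3 cat., toluene, 60 °C) should form the C3–C4 bond and give the 3-aroyl-4-methylidene lactone F5. Iodine-mediated 5-endo iodoetherification by the enol oxygen with loss of HI (I2, NaHCO3, MeCN) then forms the O1–C5 bond and aromatises the ring, and the route is rejoined at 13.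

**Further compounds**

F1 | step 8 | 4-[(3R,3aR)-6-[4-(benzyloxy)-3-methoxyphenyl]-1-oxo-3a,4-dihydro-1H,3H-furo[3,4-c]furan-3-yl]-2-methoxyphenyl 2,2-dimethylpropanoate | O=C1O[C@@H](c3ccc(OC(=O)C(C)(C)C)c(OC)c3)[C@H]2COC(c4ccc(OCc5ccccc5)c(OC)c4)=C12
F2 | step 8 | 4-[(3R,3aR,6R,6aS)-6-[4-(benzyloxy)-3-methoxyphenyl]-1-oxotetrahydro-1H,3H-furo[3,4-c]furan-3-yl]-2-methoxyphenyl 2,2-dimethylpropanoate | O=C1O[C@@H](c3ccc(OC(=O)C(C)(C)C)c(OC)c3)[C@H]2CO[C@@H](c4ccc(OCc5ccccc5)c(OC)c4)[C@@H]12
F3 | step 9 | 4-[(3R,3aR,6R,6aS)-6-[4-(acetyloxy)-3-methoxyphenyl]-1-oxotetrahydro-1H,3H-furo[3,4-c]furan-3-yl]-2-methoxyphenyl 2,2-dimethylpropanoate | O=C1O[C@@H](c3ccc(OC(=O)C(C)(C)C)c(OC)c3)[C@H]2CO[C@@H](c4ccc(OC(C)=O)c(OC)c4)[C@@H]12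
F4 | step 9 | 4-[(3R,3aR,6S,6aS)-6-[4-(acetyloxy)-3-methoxyphenyl]-1-oxotetrahydro-1H,3H-furo[3,4-c]furan-3-yl]-2-methoxyphenyl 2,2-dimethylpropanoate | O=C1O[C@@H](c3ccc(OC(=O)C(C)(C)C)c(OC)c3)[C@H]2CO[C@H](c4ccc(OC(C)=O)c(OC)c4)[C@@H]12
F5 | step 7 | 4-[(2R)-4-[4-(benzyloxy)-3-methoxybenzoyl]-3-methylidene-5-oxooxolan-2-yl]-2-methoxyphenyl 2,2-dimethylpropanoate | C=C1[C@H](c2ccc(OC(=O)C(C)(C)C)c(OC)c2)OC(=O)C1C(=O)c1ccc(OCc2ccccc2)c(OC)c1
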